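**Retrosynthetic overview**
1. Atom labels (labdane type): ring A = C1–C5 and C10 (C4 gem-dimethyl, C10 methyl); ring B = C5–C10 (C6 OAc, C8 methyl, C9 OH); side chain C11–C12; butenolide C13–C16. Late disconnections: the O-acetyl group; C12–C13 (B-alkyl Suzuki–Miyaura coupling with 3-bromobutenolide); C11=C12 and C9–O (9α,11-epoxide of a C9 exo-methylene, one-carbon homologation).
2. The 6β-OH comes from a C6 ketone (hydride from the open α face). C5–H and C6–O come from α-face hydroboration of a C5=C6 alkene. The C9 exo-methylene comes from a C9 ketone.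
3. Key disconnection C6–C7 (closes ring B): Me2AlCl-promoted 6-endo cyclisation of monocyclic dienone 11. The CH2 terminus (C6) of the exocyclic C5=C6 methylene on ring A adds to the β-carbon (C7) of the isopropenyl ketone C7=C8–C9(=O) carried by C10.
4. Enabling feature: C5 lies between the quaternary carbons C4 and C10. The C5=C6 methylene therefore has no allylic hydrogen, and the C5 cation can only lose a proton from C6. The C5=C6 alkene and the C9 ketone left behind are the handles for C5, C6, C8 and C9.
5. Ring order: ring A is bought (2,2,6-trimethylcyclohexanone; C10 set by Pd-catalysed decarboxylative asymmetric allylation), ring B is closed in step 8, and the butenolide ring is bought and attached in step 15.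

Key step: step 8

Assumption: the (R)-enantiomer of t-Bu-PHOX is taken to deliver the (R)-ketone 5, the mirror image of the sense known for the (S)-ligand with 2-alkylcyclohexanone enol carbonates.
Assumption: isopropenylmagnesium bromide (9, THF solution) and 3-bromofuran-2(5H)-one (21) are taken as commercial.

Step 1
Reactants: 1 2,2,6-trimethylcyclohexan-1-one; 2 allyl chloroformate
Product: 4 prop-2-en-1-yl 2,6,6-trimethylcyclohex-1-en-1-yl carbonate, via lithium enolate 3 (not isolated)
Conditions: LiN(SiMe3)2, THF, 0 °C; then 2, −78 → 0 °C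
Reagents that add atoms: none
Why: Enolate O-acylation; the ketone has a single enolisable position and the hard chloroformate should acylate the tetrasubstituted lithium enolate on oxygen.

Step 2
Reactants: 4 prop-2-en-1-yl 2,6,6-trimethylcyclohex-1-en-1-yl carbonate
Product: 5 (R)-2,2,6-trimethyl-6-(prop-2-en-1-yl)cyclohexan-1-one
Conditions: Pd2(dba)3 (2.5 mol%), (R)-t-Bu-PHOX [(R)-4-tert-butyl-2-(2-diphenylphosphinophenyl)-4,5-dihydrooxazole] (6 mol%), THF, 25 °C
Reagents that add atoms: none
Why: Decarboxylative asymmetric allylic alkylation (Tsuji type); the chiral Pd–PHOX allyl/enolate pair should recombine on one enolate face and set the quaternary C10.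

Step 3
Reactants: 5 (R)-2,2,6-trimethyl-6-(prop-2-en-1-yl)cyclohexan-1-one
Product: 6 (R)-2,2,6-trimethyl-6-[(E)-prop-1-en-1-yl]cyclohexan-1-one
Conditions: PdCl2(MeCN)2 (5 mol%), toluene, 60 °C
Reagents that add atoms: none
Why: Metal-hydride alkene isomerisation to the more stable (E)-propenyl group; the quaternary C10 has no hydrogen and cannot be touched.

Step 4
Reactants: 6 (R)-2,2,6-trimethyl-6-[(E)-prop-1-en-1-yl]cyclohexan-1-one
Product: 7 (R)-1,3,3-trimethyl-2-methylidene-1-[(E)-prop-1-en-1-yl]cyclohexane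
Conditions: Ph3PCH3Br, KOtBu, toluene, 100 °C
Reagents that add atoms: methyltriphenylphosphonium bromide, C[P+](c1ccccc1)(c1ccccc1)c1ccccc1.[Br-]
Why: Wittig methylenation under forcing, salt-free conditions for a ketone flanked by two quaternary carbons; there is no α-hydrogen, so no enolisation or epimerisation can compete.

Step 5
Reactants: 7 (R)-1,3,3-trimethyl-2-methylidene-1-[(E)-prop-1-en-1-yl]cyclohexane
Product: 8 (S)-1,3,3-trimethyl-2-methylidenecyclohexane-1-carbaldehyde
Conditions: K2OsO4·2H2O (2 mol%), NaIO4, 2,6-lutidine, 1,4-dioxane/H2O, 20 °C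
Reagents that add atoms: sodium periodate, [Na+].[O-]I(=O)(=O)=O (oxygen relayed through OsO4, O=[Os](=O)(=O)=O, formed from K2OsO4·2H2O)
Why: Lemieux–Johnson oxidative cleavage; the exposed 1,2-disubstituted propenyl alkene should be osmylated in preference to the exocyclic methylene, which is buried between the quaternary C4 and C10.

Step 6
Reactants: 8 (S)-1,3,3-trimethyl-2-methylidenecyclohexane-1-carbaldehyde; 9 isopropenylmagnesium bromide
Product: 10 2-methyl-1-[(1S)-1,3,3-trimethyl-2-methylidenecyclohexyl]prop-2-en-1-ol (both carbinol epimers)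
Conditions: THF, −78 → 0 °C
Reagents that add atoms: none
Why: Grignard 1,2-addition to the neopentyl aldehyde; the new carbinol centre (C9) forms without control and is erased in step 7.

Step 7
Reactants: 10 2-methyl-1-[(1S)-1,3,3-trimethyl-2-methylidenecyclohexyl]prop-2-en-1-ol
Product: 11 2-methyl-1-[(1S)-1,3,3-trimethyl-2-methylidenecyclohexyl]prop-2-en-1-one
Conditions: Dess–Martin periodinane, pyridine, CH2Cl2, 0 °C
Reagents that add atoms: none
Why: Dess–Martin oxidation of the allylic alcohol; both C9 epimers converge on one vinyl ketone under neutral conditions that leave the two alkenes alone.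

Step 8
Reactants: 11 2-methyl-1-[(1S)-1,3,3-trimethyl-2-methylidenecyclohexyl]prop-2-en-1-one
Product: 13 (2R,8aS)-2,5,5,8a-tetramethyl-3,5,6,7,8,8a-hexahydronaphthalen-1(2H)-one, via aluminium enolate 12 (not isolated)
Conditions: Me2AlCl (1.5 equiv), CH2Cl2 (0.01 M), −78 → 0 °C; then MeOH, K2CO3 (cat.), 25 °C
Reagents that add atoms: none
Why: Me2AlCl complexes the C9 carbonyl and the CH2 terminus (C6) of the exocyclic alkene adds to the enone β-carbon C7 through a six-membered chair-like array, giving a tertiary C5 cation/aluminium enolate zwitterion; because C4 and C10 are quaternary the cation can only lose a proton from C6, an Al–CH3 group takes it up as methane, and the C5=C6 alkene and enolate 12 result. The closest known reaction type is the Lewis-acid-initiated cation–olefin (conjugate ene-type) cyclisation of alkenyl enones with alkylaluminium chlorides. Ring B closes in the 6-endo-trig mode with respect to both the enone and the nucleophilic alkene. The only new stereocentre, C8, is set under thermodynamic control when 12 is protonated and equilibrated with K2CO3/MeOH: the methyl group should take the pseudo-equatorial α position, away from the axial C10 methyl. The step needs C6–C7 bond formation and proton loss to outrun Wagner–Meerwein shifts of the C5 cation and polymerisation of the vinyl ketone; low temperature, the proton-scavenging Lewis acid, the internal enolate base and high dilution should secure this, and the new alkene cannot move into conjugation because C10 is quaternary.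

Step 9
Reactants: 13 (2R,8aS)-2,5,5,8a-tetramethyl-3,5,6,7,8,8a-hexahydronaphthalen-1(2H)-one
Product: 15 (1S,3R,4aS,8aS)-3,4a,8,8-tetramethyldecahydronaphthalene-1,4-diol (C4 epimers; 6α-OH and 5α-H in labdane labels), via organoborane adduct 14 (not isolated)
Conditions: BH3·THF (4 equiv), THF, 0 → 40 °C; then NaOH, H2O2, H2O, 0 → 25 °C
Reagents that add atoms: hydrogen peroxide, OO
Why: Hydroboration–oxidation; syn addition to C5=C6 from the α face (the β face is closed by the axial C4 and C10 methyls) should set the 5α-H ring fusion with boron at the less substituted C6, while the C9 ketone is reduced without control and restored in step 10.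

Step 10
Reactants: 15 (1S,3R,4aS,8aS)-3,4a,8,8-tetramethyldecahydronaphthalene-1,4-diol
Product: 16 (2R,4aS,8aS)-2,5,5,8a-tetramethyloctahydronaphthalene-1,4-dione
Conditions: Dess–Martin periodinane (3 equiv), pyridine, CH2Cl2, 0 → 25 °C
Reagents that add atoms: none
Why: Dess–Martin oxidation of both secondary alcohols under buffered, non-enolising conditions, so the kinetically installed trans ring fusion at C5 (now α to the C6 ketone) should be kept.

Step 11
Reactants: 16 (2R,4aS,8aS)-2,5,5,8a-tetramethyloctahydronaphthalene-1,4-dione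
Product: 17 (2R,4R,4aS,8aS)-4-hydroxy-2,5,5,8a-tetramethyloctahydronaphthalen-1(2H)-one
Conditions: NaBH4 (1 equiv), MeOH/CH2Cl2, −40 °C
Reagents that add atoms: none
Why: Chemo- and stereoselective hydride reduction; the C6 carbonyl should react before the C9 carbonyl (flanked by quaternary C10 and substituted C8), and hydride should enter from the α face to give the axial 6β-alcohol, which also locks C5 against epimerisation.

Step 12
Reactants: 17 (2R,4R,4aS,8aS)-4-hydroxy-2,5,5,8a-tetramethyloctahydronaphthalen-1(2H)-one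
Product: 18 (1R,3R,4aS,8aS)-3,4a,8,8-tetramethyl-4-methylidenedecahydronaphthalen-1-ol
Conditions: Ph3PCH3Br, KOtBu (excess), THF/toluene, 70 °C
Reagents that add atoms: methyltriphenylphosphonium bromide, C[P+](c1ccccc1)(c1ccccc1)c1ccccc1.[Br-]
Why: Wittig methylenation of the hindered C9 ketone with the C6 hydroxyl carried as its alkoxide; any epimerisation at C8 under the base can only lead to the favoured equatorial 8α-methyl.

Step 13
Reactants: 18 (1R,3R,4aS,8aS)-3,4a,8,8-tetramethyl-4-methylidenedecahydronaphthalen-1-ol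
Product: 19 (1R,2R,4R,4aS,8aS)-2,5,5,8a-tetramethyloctahydro-2H-spiro[naphthalene-1,2'-oxiran]-4-ol (9α,11-epoxide)
Conditions: dimethyldioxirane, acetone, 0 °C
Reagents that add atoms: dimethyldioxirane, CC1(C)OO1
Why: Dioxirane epoxidation of the exocyclic alkene from the α face, since the β face is shielded by the adjacent axial C10 methyl; this places the C9 oxygen α and C11 β.

Step 14
Reactants: 19 (1R,2R,4R,4aS,8aS)-2,5,5,8a-tetramethyloctahydro-2H-spiro[naphthalene-1,2'-oxiran]-4-ol
Product: 20 (1R,3R,4R,4aS,8aS)-4-ethenyl-3,4a,8,8-tetramethyldecahydronaphthalene-1,4-diol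
Conditions: Me3S+ I− (6 equiv), n-BuLi (5.5 equiv), THF, −10 → 25 °C
Reagents that add atoms: trimethylsulfonium iodide, C[S+](C)C.[I-]
Why: One-carbon homologation of a terminal epoxide to an allylic alcohol with dimethylsulfonium methylide (ylide opening at the CH2 carbon C11, then base-induced loss of dimethyl sulfide); the C9–O bond is not broken, so the 9α-OH configuration is retained.

Step 15
Reactants: 20 (1R,3R,4R,4aS,8aS)-4-ethenyl-3,4a,8,8-tetramethyldecahydronaphthalene-1,4-diol; 21 3-bromofuran-2(5H)-one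
Product: 23 3-{2-[(1R,2R,4R,4aS,8aS)-1,4-dihydroxy-2,5,5,8a-tetramethyldecahydronaphthalen-1-yl]ethyl}furan-2(5H)-one, via B-alkyl-9-BBN adduct 22 (not isolated)
Conditions: 9-BBN (3 equiv), THF, 0 → 50 °C; then 21, Pd(dppf)Cl2 (5 mol%), AsPh3 (10 mol%), K3PO4 (aq), DMF, 25 °C
Reagents that add atoms: none
Why: Anti-Markovnikov hydroboration of the vinyl group followed by B-alkyl Suzuki–Miyaura coupling with the α-bromo enoate-type bromide forms C12–C13 and delivers the α-substituted butenolide directly; no stereocentre is touched.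

Step 16
Reactants: 23 3-{2-[(1R,2R,4R,4aS,8aS)-1,4-dihydroxy-2,5,5,8a-tetramethyldecahydronaphthalen-1-yl]ethyl}furan-2(5H)-one
Product: 24 (1R,3R,4R,4aS,8aS)-4-hydroxy-3,4a,8,8-tetramethyl-4-[2-(2-oxo-2,5-dihydrofuran-3-yl)ethyl]decahydronaphthalen-1-yl acetate
Conditions: Ac2O, 4-(dimethylamino)pyridine, pyridine, 40 °C
Reagents that add atoms: acetic anhydride, CC(=O)OC(C)=O
Why: Nucleophile-catalysed O-acylation; only the secondary 6β-hydroxyl should be acetylated, the tertiary C9 hydroxyl being inert under these conditions.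

**Compound list**
1 | 2,2,6-trimethylcyclohexan-1-one (racemic) | CC1CCCC(C)(C)C1=O | starting material
2 | allyl chloroformate | C=CCOC(=O)Cl | starting material
3 | lithium 2,6,6-trimethylcyclohex-1-en-1-olate | [Li]OC1=C(C)CCCC1(C)C | intermediate
4 | prop-2-en-1-yl 2,6,6-trimethylcyclohex-1-en-1-yl carbonate | C=CCOC(=O)OC1=C(C)CCCC1(C)C | intermediate
5 | (R)-2,2,6-trimethyl-6-(prop-2-en-1-yl)cyclohexan-1-one | C=CC[C@@]1(C)CCCC(C)(C)C1=O | intermediate
6 | (R)-2,2,6-trimethyl-6-[(E)-prop-1-en-1-yl]cyclohexan-1-one | C/C=C/[C@@]1(C)CCCC(C)(C)C1=O | intermediate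
7 | (R)-1,3,3-trimethyl-2-methylidene-1-[(E)-prop-1-en-1-yl]cyclohexane | C/C=C/[C@@]1(C)CCCC(C)(C)C1=C | intermediate
8 | (S)-1,3,3-trimethyl-2-methylidenecyclohexane-1-carbaldehyde | O=C[C@@]1(C)CCCC(C)(C)C1=C | intermediate
9 | isopropenylmagnesium bromide | CC(=C)[Mg]Br | starting material
10 | 2-methyl-1-[(1S)-1,3,3-trimethyl-2-methylidenecyclohexyl]prop-2-en-1-ol (carbinol epimers) | CC(=C)C(O)[C@@]1(C)CCCC(C)(C)C1=C | intermediate
11 | 2-methyl-1-[(1S)-1,3,3-trimethyl-2-methylidenecyclohexyl]prop-2-en-1-one | CC(=C)C(=O)[C@@]1(C)CCCC(C)(C)C1=C | intermediate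
12 | chloro(methyl)aluminium enolate of 13 (O–Al on C9, C8=C9, C5=C6) | C1C(C)=C(O[Al](C)Cl)[C@@]2(C)CCCC(C)(C)C2=C1 | intermediate
13 | (2R,8aS)-2,5,5,8a-tetramethyl-3,5,6,7,8,8a-hexahydronaphthalen-1(2H)-one | C1[C@@H](C)C(=O)[C@@]2(C)CCCC(C)(C)C2=C1 | intermediate
14 | organoborane adduct of 13 (C6–BH2 on the α face, 5α-H, C9–O–BH2) | [BH2][C@H]1C[C@@H](C)C(O[BH2])[C@@]2(C)CCCC(C)(C)[C@H]12 | intermediate
15 | (1S,3R,4aS,8aS)-3,4a,8,8-tetramethyldecahydronaphthalene-1,4-diol (C4 epimers) | O[C@H]1C[C@@H](C)C(O)[C@@]2(C)CCCC(C)(C)[C@H]12 | intermediate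
16 | (2R,4aS,8aS)-2,5,5,8a-tetramethyloctahydronaphthalene-1,4-dione | O=C1C[C@@H](C)C(=O)[C@@]2(C)CCCC(C)(C)[C@H]12 | intermediate
17 | (2R,4R,4aS,8aS)-4-hydroxy-2,5,5,8a-tetramethyloctahydronaphthalen-1(2H)-one | O[C@@H]1C[C@@H](C)C(=O)[C@@]2(C)CCCC(C)(C)[C@H]12 | intermediate
18 | (1R,3R,4aS,8aS)-3,4a,8,8-tetramethyl-4-methylidenedecahydronaphthalen-1-ol | O[C@@H]1C[C@@H](C)C(=C)[C@@]2(C)CCCC(C)(C)[C@H]12 | intermediate
19 | (1R,2R,4R,4aS,8aS)-2,5,5,8a-tetramethyloctahydro-2H-spiro[naphthalene-1,2'-oxiran]-4-ol | O[C@@H]1C[C@@H](C)[C@]3(CO3)[C@@]2(C)CCCC(C)(C)[C@H]12 | intermediate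
20 | (1R,3R,4R,4aS,8aS)-4-ethenyl-3,4a,8,8-tetramethyldecahydronaphthalene-1,4-diol | O[C@@H]1C[C@@H](C)[C@](O)(C=C)[C@@]2(C)CCCC(C)(C)[C@H]12 | intermediate
21 | 3-bromofuran-2(5H)-one | O=C1OCC=C1Br | starting material
22 | 9-{2-[(1R,2R,4R,4aS,8aS)-1,4-dihydroxy-2,5,5,8a-tetramethyldecahydronaphthalen-1-yl]ethyl}-9-borabicyclo[3.3.1]nonane | O[C@@H]1C[C@@H](C)[C@](O)(CCB3C4CCCC3CCC4)[C@@]2(C)CCCC(C)(C)[C@H]12 | intermediate
23 | 3-{2-[(1R,2R,4R,4aS,8aS)-1,4-dihydroxy-2,5,5,8a-tetramethyldecahydronaphthalen-1-yl]ethyl}furan-2(5H)-one | O[C@@H]1C[C@@H](C)[C@](O)(CCC2=CCOC2=O)[C@@]2(C)CCCC(C)(C)[C@H]12 | intermediate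
24 | (1R,3R,4R,4aS,8aS)-4-hydroxy-3,4a,8,8-tetramethyl-4-[2-(2-oxo-2,5-dihydrofuran-3-yl)ethyl]decahydronaphthalen-1-yl acetate | CC(=O)O[C@@H]1C[C@@H](C)[C@](O)(CCC2=CCOC2=O)[C@@]2(C)CCCC(C)(C)[C@H]12 | target

**Step count and risks**
Total step count: 16. Longest linear sequence: 16 steps (from 2,2,6-trimethylcyclohexan-1-one).

Most likely to fail, step 8. The C5 cation may be diverted by a Wagner–Meerwein methyl shift from C4, or the zwitterion may revert and the vinyl ketone polymerise, before the C6 proton is lost. Fallback: the route leaves from 11 and closes the same C6–C7 bond by an acyl radical instead of a cation. Dimethyldioxirane should epoxidise only the electron-rich exocyclic methylene of 11 (the enone alkene is electron-poor) to give 2-methyl-1-[(4S)-4,8,8-trimethyl-1-oxaspiro[2.5]octan-4-yl]prop-2-en-1-one F1. BF3·OEt2 in CH2Cl2 at −78 °C should rearrange the epoxide by 1,2-hydride shift to (2S)-2,6,6-trimethyl-2-(2-methylprop-2-enoyl)cyclohexane-1-carbaldehyde F2 (both C1 epimers). Photocatalytic hydrogen-atom abstraction from the formyl group with (Bu4N)4W10O32 (390 nm, MeCN, 25 °C) should then generate the acyl radical, which adds 6-endo to C7. The trans-fused product, to be separated from its ring-fusion epimer, is dione 16, where the route is rejoined; steps 9 and 10 are then not needed.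

Second, step 14. Substitution at C11 of the hindered spiro-epoxide by the ylide may be slow, and the lithium iodide present may instead trigger rearrangement of the epoxide. Fallback: the route leaves from 18 and avoids substitution at C11. Dihydroxylation of the exocyclic alkene from the α face (K2OsO4·2H2O cat., N-methylmorpholine N-oxide, acetone/H2O) should give (1R,2R,4R,4aS,8aS)-1-(hydroxymethyl)-2,5,5,8a-tetramethyldecahydronaphthalene-1,4-diol F3. Selective oxidation of the primary alcohol with (2,2,6,6-tetramethylpiperidin-1-yl)oxyl (cat.) and PhI(OAc)2 should give (1R,2R,4R,4aS,8aS)-1,4-dihydroxy-2,5,5,8a-tetramethyldecahydronaphthalene-1-carbaldehyde F4. Wittig methylenation (Ph3PCH3Br, KOtBu, THF, 0 °C) should convert this into 20, where the route is rejoined.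

Third, step 5. Chemoselectivity may be lost through osmylation of the exocyclic methylene as well as the propenyl group, or through over-oxidation. Fallback: the route leaves from 6 and cleaves the propenyl group before the second alkene exists. Ozonolysis (O3, CH2Cl2, −78 °C; Me2S) should give (1R)-1,3,3-trimethyl-2-oxocyclohexane-1-carbaldehyde F5. Grignard reagent 9 should add only to the aldehyde, not to the doubly neopentyl ketone, giving (6R)-6-(1-hydroxy-2-methylprop-2-en-1-yl)-2,2,6-trimethylcyclohexan-1-one F6. Silylation (t-BuMe2SiOTf, 2,6-lutidine) should give (6R)-6-{1-[tert-butyl(dimethyl)silyl]oxy-2-methylprop-2-en-1-yl}-2,2,6-trimethylcyclohexan-1-one F7, which blocks retro-aldol cleavage. Wittig methylenation (Ph3PCH3Br, KOtBu, toluene, 100 °C) should give tert-butyl(dimethyl){2-methyl-1-[(1S)-1,3,3-trimethyl-2-methylidenecyclohexyl]prop-2-en-1-yl}oxysilane F8. Desilylation with Bu4NF returns alcohol 10, where the route is rejoined.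

**Further compounds**
F1 | step 8 | 2-methyl-1-[(4S)-4,8,8-trimethyl-1-oxaspiro[2.5]octan-4-yl]prop-2-en-1-one (epoxide epimers) | CC(=C)C(=O)[C@@]1(C)CCCC(C)(C)C12CO2
F2 | step 8 | (2S)-2,6,6-trimethyl-2-(2-methylprop-2-enoyl)cyclohexane-1-carbaldehyde (C1 epimers) | CC(=C)C(=O)[C@@]1(C)CCCC(C)(C)C1C=O
F3 | step 14 | (1R,2R,4R,4aS,8aS)-1-(hydroxymethyl)-2,5,5,8a-tetramethyldecahydronaphthalene-1,4-diol | O[C@@H]1C[C@@H](C)[C@](O)(CO)[C@@]2(C)CCCC(C)(C)[C@H]12
F4 | step 14 | (1R,2R,4R,4aS,8aS)-1,4-dihydroxy-2,5,5,8a-tetramethyldecahydronaphthalene-1-carbaldehyde | O[C@@H]1C[C@@H](C)[C@](O)(C=O)[C@@]2(C)CCCC(C)(C)[C@H]12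
F5 | step 5 | (1R)-1,3,3-trimethyl-2-oxocyclohexane-1-carbaldehyde | O=C[C@@]1(C)CCCC(C)(C)C1=O
F6 | step 5 | (6R)-6-(1-hydroxy-2-methylprop-2-en-1-yl)-2,2,6-trimethylcyclohexan-1-one (carbinol epimers) | CC(=C)C(O)[C@@]1(C)CCCC(C)(C)C1=O
F7 | step 5 | (6R)-6-{1-[tert-butyl(dimethyl)silyl]oxy-2-methylprop-2-en-1-yl}-2,2,6-trimethylcyclohexan-1-one | CC(=C)C(O[Si](C)(C)C(C)(C)C)[C@@]1(C)CCCC(C)(C)C1=O
F8 | step 5 | tert-butyl(dimethyl){2-methyl-1-[(1S)-1,3,3-trimethyl-2-methylidenecyclohexyl]prop-2-en-1-yl}oxysilane | CC(=C)C(O[Si](C)(C)C(C)(C)C)[C@@]1(C)CCCC(C)(C)C1=C
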